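## Retrosynthetic overview

1. Target ⇐ hexaphenolic dimer with a C4 ketone in the lower unit: global hydrogenolysis of the benzyl ethers, then substrate-controlled NaBH4 reduction sets the lower C4.
2. Lower ring C ⇐ C–O disconnection (C3–O and O1–C2): catalytic enantioselective epoxidation/6-endo oxa-cyclisation of a 2'-hydroxychalcone, made by Claisen–Schmidt condensation on a 5-(flavan-4-yl)gallacetophenone.
3. Interflavanyl C4–C6 bond ⇐ Friedel–Crafts capture of an ent-oritin-type flavan-4-yl cation by dibenzyl gallacetophenone.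
4. Upper ring C ⇐ the same C–O-forming oxidative cyclisation (mirror-image ligand) of the simple chalcone from dibenzyl gallacetophenone and 4-benzyloxybenzaldehyde.
5. Ring order: rings A and B are bought in; upper ring C is closed first, lower ring C second.

Assumption: the catalyst made from La(OiPr)3 and (R)-BINOL is taken to give the (αS,βR)-epoxide and the (S)-ligand its mirror image; if the sense is the opposite, the two ligands are exchanged between steps 3 and 7, since both antipodes are used.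

## Route

Step 1
Reactants: 1 gallacetophenone [1-(2,3,4-trihydroxyphenyl)ethan-1-one]
Product: 2 1-[3,4-bis(benzyloxy)-2-hydroxyphenyl]ethan-1-one
Conditions: BnBr (2.1 equiv), K2CO3 (2.2 equiv), DMF, rt, 16 h
Reagents that add atoms: benzyl bromide, BrCc1ccccc1
Why: Williamson ether synthesis in which the 2-OH, hydrogen-bonded to the acetyl carbonyl, is the least acidic and least nucleophilic phenol, so two equivalents of benzyl bromide cap only O-3 and O-4; no stereocentre is formed.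

Step 2
Reactants: 2 1-[3,4-bis(benzyloxy)-2-hydroxyphenyl]ethan-1-one; 3 4-(benzyloxy)benzaldehyde
Product: 4 (E)-1-[3,4-bis(benzyloxy)-2-hydroxyphenyl]-3-[4-(benzyloxy)phenyl]prop-2-en-1-one
Conditions: KOH (aq 50 %), EtOH, rt, 24 h
Reagents that add atoms: none
Why: Claisen–Schmidt condensation (crossed aldol, then E1cB loss of water) of a methyl ketone with a non-enolisable aldehyde gives the thermodynamically favoured E-enone; no stereocentre is formed.

Step 3
Reactants: 4 (E)-1-[3,4-bis(benzyloxy)-2-hydroxyphenyl]-3-[4-(benzyloxy)phenyl]prop-2-en-1-one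
Product: 6 (2S,3S)-7,8-bis(benzyloxy)-2-[4-(benzyloxy)phenyl]-3-hydroxychroman-4-one, via epoxide 5 (not isolated)
Conditions: La(OiPr)3 (10 mol %), (R)-BINOL (10 mol %), Ph3As=O (10 mol %), t-BuOOH (1.5 equiv, decane), 4 Å MS, THF, argon, 0 °C to rt
Reagents that add atoms: tert-butyl hydroperoxide, CC(C)(C)OO
Why: Proposed new method: the free 2'-OH and the carbonyl oxygen of 4 bind the La centre as a six-membered aryloxide–ketone chelate that holds the enone s-cis in the binaphthoxide pocket, so the La-bound tert-butyl peroxide adds to one enone face (Weitz–Scheffer epoxidation) to give trans-epoxide 5, whose La-bound aryloxide then opens the Lewis-acid-activated oxirane at the benzylic carbon in a 6-endo SN2 step, so C3 keeps the oxirane configuration and C2 is set trans to it by inversion (2S,3S); the closest known reaction types are the La(OiPr)3/BINOL/Ph3As=O-catalysed hydroperoxide epoxidation of chalcones that carry no free phenol and the racemic Algar–Flynn–Oyamada epoxidation/cyclisation of 2'-hydroxychalcones.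

Step 4
Reactants: 6 (2S,3S)-7,8-bis(benzyloxy)-2-[4-(benzyloxy)phenyl]-3-hydroxychroman-4-one
Product: 7 (2S,3R,4S)-7,8-bis(benzyloxy)-2-[4-(benzyloxy)phenyl]chromane-3,4-diol
Conditions: NaBH4 (1.5 equiv), MeOH/THF, 0 °C
Reagents that add atoms: none
Why: NaBH4 reduction of the aryl ketone, in which axial hydride delivery to C4 of the 2,3-trans dihydroflavonol gives the equatorial 4-OH trans to the 3-OH (4S); this centre is in any case erased in step 5.

Step 5
Reactants: 7 (2S,3R,4S)-7,8-bis(benzyloxy)-2-[4-(benzyloxy)phenyl]chromane-3,4-diol; 2 1-[3,4-bis(benzyloxy)-2-hydroxyphenyl]ethan-1-one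
Product: 9 1-{3,4-bis(benzyloxy)-5-[(2S,3R,4S)-7,8-bis(benzyloxy)-2-[4-(benzyloxy)phenyl]-3-hydroxychroman-4-yl]-2-hydroxyphenyl}ethan-1-one, via flavan-4-yl cation 8 (not isolated)
Conditions: Sc(OTf)3 (10 mol %), 2 in fivefold excess (surplus recovered), CH2Cl2/1,4-dioxane (1:1), 0 °C, 7 added over 2 h; chromatography
Reagents that add atoms: none
Why: Friedel–Crafts alkylation by an SN1 path, in which Sc(OTf)3 ionises the benzylic 4-OH (lost as water) to cation 8, stabilised by the para 7-benzyloxy group, and C5 of 2 (para to the free OH, ortho to OBn, the most nucleophilic free position) captures it; the planar cation is taken on both faces, the wanted 3,4-cis epimer (attack on the face of the 3-OH, anti to the 2-aryl group) is expected as roughly 40 % of the adduct beside the 3,4-trans epimer, is separated by chromatography and is recognised by its small J(3,4) of about 6 Hz.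

Step 6
Reactants: 9 1-{3,4-bis(benzyloxy)-5-[(2S,3R,4S)-7,8-bis(benzyloxy)-2-[4-(benzyloxy)phenyl]-3-hydroxychroman-4-yl]-2-hydroxyphenyl}ethan-1-one; 3 4-(benzyloxy)benzaldehyde
Product: 10 (E)-1-{3,4-bis(benzyloxy)-5-[(2S,3R,4S)-7,8-bis(benzyloxy)-2-[4-(benzyloxy)phenyl]-3-hydroxychroman-4-yl]-2-hydroxyphenyl}-3-[4-(benzyloxy)phenyl]prop-2-en-1-one
Conditions: KOH (aq 50 %), EtOH/THF, rt, 36 h
Reagents that add atoms: none
Why: Claisen–Schmidt condensation as in step 2; the three flavan stereocentres have no hydrogen alpha to a carbonyl and are untouched by base, and no new stereocentre is formed.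

Step 7
Reactants: 10 (E)-1-{3,4-bis(benzyloxy)-5-[(2S,3R,4S)-7,8-bis(benzyloxy)-2-[4-(benzyloxy)phenyl]-3-hydroxychroman-4-yl]-2-hydroxyphenyl}-3-[4-(benzyloxy)phenyl]prop-2-en-1-one
Product: 12 (2R,3R)-7,8-bis(benzyloxy)-6-[(2S,3R,4S)-7,8-bis(benzyloxy)-2-[4-(benzyloxy)phenyl]-3-hydroxychroman-4-yl]-2-[4-(benzyloxy)phenyl]-3-hydroxychroman-4-one, via epoxide 11 (not isolated)
Conditions: La(OiPr)3 (10 mol %), (S)-BINOL (10 mol %), Ph3As=O (10 mol %), t-BuOOH (1.5 equiv, decane), 4 Å MS, THF, argon, 0 °C to rt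
Reagents that add atoms: tert-butyl hydroperoxide, CC(C)(C)OO
Why: Proposed new method: the same chelation-directed La(OiPr)3/BINOL peroxide epoxidation and 6-endo opening of epoxide 11 by the La-bound aryloxide as in step 3, now with the (S)-ligand, so that catalyst control (the remote upper unit should exert no significant bias) fixes the lower C3 from the oxirane and C2 by inversion as (2R,3R); the closest known reaction types are the La(OiPr)3/BINOL/Ph3As=O-catalysed hydroperoxide epoxidation of chalcones and the racemic Algar–Flynn–Oyamada reaction.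

Step 8
Reactants: 12 (2R,3R)-7,8-bis(benzyloxy)-6-[(2S,3R,4S)-7,8-bis(benzyloxy)-2-[4-(benzyloxy)phenyl]-3-hydroxychroman-4-yl]-2-[4-(benzyloxy)phenyl]-3-hydroxychroman-4-one
Product: 13 (2R,3R)-3,7,8-trihydroxy-2-(4-hydroxyphenyl)-6-[(2S,3R,4R)-3,7,8-trihydroxy-2-(4-hydroxyphenyl)chroman-4-yl]chroman-4-one
Conditions: H2 (1 atm), Pd(OH)2/C, THF/MeOH (1:1), rt
Reagents that add atoms: none
Why: Catalytic hydrogenolysis of the six benzyl ethers under neutral conditions, which the oxygen-conjugated aryl ketone, the ring C ethers and the alcohols survive; no stereocentre is touched.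

Step 9
Reactants: 13 (2R,3R)-3,7,8-trihydroxy-2-(4-hydroxyphenyl)-6-[(2S,3R,4R)-3,7,8-trihydroxy-2-(4-hydroxyphenyl)chroman-4-yl]chroman-4-one
Product: 14 (2R,3S,4R)-2-(4-hydroxyphenyl)-6-[(2S,3R,4R)-3,7,8-trihydroxy-2-(4-hydroxyphenyl)chroman-4-yl]chromane-3,4,7,8-tetrol
Conditions: NaBH4 (excess), MeOH, argon, 0 °C; neutral work-up (weak-acid resin to pH 6–7), Sephadex LH-20
Reagents that add atoms: none
Why: NaBH4 reduction of a 2,3-trans dihydroflavonol, in which axial hydride delivery to C4 gives the equatorial 4-OH trans to the 3-OH (4R, the usual course from 2,3-trans dihydroflavonols to 2,3-trans-3,4-trans flavan-3,4-diols), while the upper unit has no reducible group.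

## Compound list

1 | gallacetophenone, 1-(2,3,4-trihydroxyphenyl)ethan-1-one | CC(=O)c1ccc(O)c(O)c1O | starting material
2 | 1-[3,4-bis(benzyloxy)-2-hydroxyphenyl]ethan-1-one | CC(=O)c1ccc(OCc2ccccc2)c(OCc2ccccc2)c1O | intermediate
3 | 4-(benzyloxy)benzaldehyde | O=Cc1ccc(OCc2ccccc2)cc1 | starting material
4 | (E)-1-[3,4-bis(benzyloxy)-2-hydroxyphenyl]-3-[4-(benzyloxy)phenyl]prop-2-en-1-one | O=C(/C=C/c1ccc(OCc2ccccc2)cc1)c1ccc(OCc2ccccc2)c(OCc2ccccc2)c1O | intermediate
5 | [3,4-bis(benzyloxy)-2-hydroxyphenyl][(2S,3R)-3-[4-(benzyloxy)phenyl]oxiran-2-yl]methanone (trans-epoxide, not isolated) | O=C(c1ccc(OCc2ccccc2)c(OCc2ccccc2)c1O)[C@H]1O[C@@H]1c1ccc(OCc2ccccc2)cc1 | intermediate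
6 | (2S,3S)-7,8-bis(benzyloxy)-2-[4-(benzyloxy)phenyl]-3-hydroxychroman-4-one (2,3-trans) | O[C@H]1[C@H](c2ccc(OCc3ccccc3)cc2)Oc2c(ccc(OCc3ccccc3)c2OCc2ccccc2)C1=O | intermediate
7 | (2S,3R,4S)-7,8-bis(benzyloxy)-2-[4-(benzyloxy)phenyl]chromane-3,4-diol (2,3-trans-3,4-trans) | O[C@H]1[C@H](c2ccc(OCc3ccccc3)cc2)Oc2c(ccc(OCc3ccccc3)c2OCc2ccccc2)[C@@H]1O | intermediate
8 | (2S,3R)-7,8-bis(benzyloxy)-2-[4-(benzyloxy)phenyl]-3-hydroxychroman-4-ylium (benzylic C4 cation, not isolated) | O[C@H]1[C@H](c2ccc(OCc3ccccc3)cc2)Oc2c(ccc(OCc3ccccc3)c2OCc2ccccc2)[CH+]1 | intermediate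
9 | 1-{3,4-bis(benzyloxy)-5-[(2S,3R,4S)-7,8-bis(benzyloxy)-2-[4-(benzyloxy)phenyl]-3-hydroxychroman-4-yl]-2-hydroxyphenyl}ethan-1-one (2,3-trans-3,4-cis) | CC(=O)c1cc([C@@H]2c3ccc(OCc4ccccc4)c(OCc4ccccc4)c3O[C@@H](c3ccc(OCc4ccccc4)cc3)[C@@H]2O)c(OCc2ccccc2)c(OCc2ccccc2)c1O | intermediate
10 | (E)-1-{3,4-bis(benzyloxy)-5-[(2S,3R,4S)-7,8-bis(benzyloxy)-2-[4-(benzyloxy)phenyl]-3-hydroxychroman-4-yl]-2-hydroxyphenyl}-3-[4-(benzyloxy)phenyl]prop-2-en-1-one | O=C(/C=C/c1ccc(OCc2ccccc2)cc1)c1cc([C@@H]2c3ccc(OCc4ccccc4)c(OCc4ccccc4)c3O[C@@H](c3ccc(OCc4ccccc4)cc3)[C@@H]2O)c(OCc2ccccc2)c(OCc2ccccc2)c1O | intermediate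
11 | {3,4-bis(benzyloxy)-5-[(2S,3R,4S)-7,8-bis(benzyloxy)-2-[4-(benzyloxy)phenyl]-3-hydroxychroman-4-yl]-2-hydroxyphenyl}[(2R,3S)-3-[4-(benzyloxy)phenyl]oxiran-2-yl]methanone (trans-epoxide, not isolated) | O=C(c1cc([C@@H]2c3ccc(OCc4ccccc4)c(OCc4ccccc4)c3O[C@@H](c3ccc(OCc4ccccc4)cc3)[C@@H]2O)c(OCc2ccccc2)c(OCc2ccccc2)c1O)[C@@H]1O[C@H]1c1ccc(OCc2ccccc2)cc1 | intermediate
12 | (2R,3R)-7,8-bis(benzyloxy)-6-[(2S,3R,4S)-7,8-bis(benzyloxy)-2-[4-(benzyloxy)phenyl]-3-hydroxychroman-4-yl]-2-[4-(benzyloxy)phenyl]-3-hydroxychroman-4-one | O[C@@H]1[C@@H](c2ccc(OCc3ccccc3)cc2)Oc2c(cc([C@@H]3c4ccc(OCc5ccccc5)c(OCc5ccccc5)c4O[C@@H](c4ccc(OCc5ccccc5)cc4)[C@@H]3O)c(OCc3ccccc3)c2OCc2ccccc2)C1=O | intermediate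
13 | (2R,3R)-3,7,8-trihydroxy-2-(4-hydroxyphenyl)-6-[(2S,3R,4R)-3,7,8-trihydroxy-2-(4-hydroxyphenyl)chroman-4-yl]chroman-4-one | O[C@@H]1[C@@H](c2ccc(O)cc2)Oc2c(cc([C@@H]3c4ccc(O)c(O)c4O[C@@H](c4ccc(O)cc4)[C@@H]3O)c(O)c2O)C1=O | intermediate
14 | (2R,3S,4R)-2-(4-hydroxyphenyl)-6-[(2S,3R,4R)-3,7,8-trihydroxy-2-(4-hydroxyphenyl)chroman-4-yl]chromane-3,4,7,8-tetrol (upper unit 2,3-trans-3,4-cis, lower unit 2,3-trans-3,4-trans) | Oc1ccc([C@H]2Oc3c(cc([C@@H]4c5ccc(O)c(O)c5O[C@@H](c5ccc(O)cc5)[C@@H]4O)c(O)c3O)[C@@H](O)[C@@H]2O)cc1 | target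

Note on descriptors: the upper C4 reads S wherever the ring it is bonded to still carries O-benzyl groups (9 to 12) and R once those oxygens are free (13, 14). The geometry is the same throughout; only the CIP ranking of the two aryl branches changes.

## Step count and risks

Total step count: 9. Longest linear sequence: 9 (1 → 2 → 4 → 6 → 7 → 9 → 10 → 12 → 13 → 14; compounds 2 and 3 are each used twice).

The three steps most likely to fail are steps 3, 5 and 7.

**Step 3 (proposed new method).** The free phenol could restructure or poison the catalyst formed from La(OiPr)3 and BINOL. Background oxa-Michael closure to the flavanone or 5-exo opening of the epoxide to a benzofuranone could compete. The enantioselectivity is untested. The fallback is known chemistry that sets out from 2 and comes back at 6. Compound 2 is capped with MOMCl/iPr2NEt (CH2Cl2) to give 1-[3,4-bis(benzyloxy)-2-(methoxymethoxy)phenyl]ethan-1-one F1. F1 is condensed with 3 (KOH, EtOH) to (E)-1-[3,4-bis(benzyloxy)-2-(methoxymethoxy)phenyl]-3-[4-(benzyloxy)phenyl]prop-2-en-1-one F2. Juliá–Colonna epoxidation of F2 (poly-D-leucine, urea–H2O2, DBU, THF) gives [3,4-bis(benzyloxy)-2-(methoxymethoxy)phenyl][(2S,3R)-3-[4-(benzyloxy)phenyl]oxiran-2-yl]methanone F3. Aqueous HCl in THF at 50 °C then removes the MOM group, and the freed phenol opens the oxirane at the benzylic carbon with inversion to give 6.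

**Step 5.** The cation is captured on both faces, so the wanted 3,4-cis epimer may be the minor product, and the electron-rich ring A of 7 or of 9 can compete with 2 for the cation. The fallback replaces intermolecular face selection by intramolecular delivery; it sets out from 7 and comes back at 9. Mitsunobu cyclodehydration (PPh3, DIAD, THF, 0 °C) closes 7, by displacement of the activated benzylic 4-OH by O-3 with inversion, to (2S,3R,4R)-7,8-bis(benzyloxy)-2-[4-(benzyloxy)phenyl]-3,4-epoxychromane F4, whose oxirane oxygen keeps the place of the 3-OH and which is used crude. Separately, 1 and B(OiPr)3 (toluene, removal of isopropanol) give the cyclic aryl borate 1-[4-hydroxy-2-(propan-2-yloxy)-1,3,2-benzodioxaborol-5-yl]ethan-1-one F5. F4 and F5 are mixed in CH2Cl2 at −40 °C: boron binds the oxirane oxygen, the benzylic C4–O bond ionises, and the aryl carbon ortho to the B–O bond is delivered to C4 from the face of the boron-bound 3-oxygen, in analogy to the syn opening of benzylic epoxides by aryl borates. After aqueous work-up only the 3,4-cis adduct 1-{2,3,4-trihydroxy-5-[(2S,3R,4R)-7,8-bis(benzyloxy)-2-[4-(benzyloxy)phenyl]-3-hydroxychroman-4-yl]phenyl}ethan-1-one F6 is expected. Dibenzylation of F6 (BnBr 2 equiv, K2CO3, DMF), with the same selectivity as in step 1, gives 9.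

**Step 7 (proposed new method on an advanced substrate).** The extra secondary alcohol and the bulk of the flavanyl group next to the chelating site may slow or derail the La-mediated epoxidation/cyclisation. The fallback is known chemistry that sets out from 9 and comes back at 12. Compound 9 is treated with excess MOMCl/iPr2NEt to give 1-{3,4-bis(benzyloxy)-5-[(2S,3R,4S)-7,8-bis(benzyloxy)-2-[4-(benzyloxy)phenyl]-3-(methoxymethoxy)chroman-4-yl]-2-(methoxymethoxy)phenyl}ethan-1-one F7. F7 is condensed with 3 (KOH, EtOH/THF) to (E)-1-{3,4-bis(benzyloxy)-5-[(2S,3R,4S)-7,8-bis(benzyloxy)-2-[4-(benzyloxy)phenyl]-3-(methoxymethoxy)chroman-4-yl]-2-(methoxymethoxy)phenyl}-3-[4-(benzyloxy)phenyl]prop-2-en-1-one F8. Juliá–Colonna epoxidation of F8 (poly-L-leucine, urea–H2O2, DBU, THF) gives {3,4-bis(benzyloxy)-5-[(2S,3R,4S)-7,8-bis(benzyloxy)-2-[4-(benzyloxy)phenyl]-3-(methoxymethoxy)chroman-4-yl]-2-(methoxymethoxy)phenyl}[(2R,3S)-3-[4-(benzyloxy)phenyl]oxiran-2-yl]methanone F9. Aqueous HCl in THF at 50 °C then removes both MOM groups and closes ring C of the lower unit to give 12.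

## Further compounds

F1 | step 3 | 1-[3,4-bis(benzyloxy)-2-(methoxymethoxy)phenyl]ethan-1-one | CC(=O)c1ccc(OCc2ccccc2)c(OCc2ccccc2)c1OCOC
F2 | step 3 | (E)-1-[3,4-bis(benzyloxy)-2-(methoxymethoxy)phenyl]-3-[4-(benzyloxy)phenyl]prop-2-en-1-one | O=C(/C=C/c1ccc(OCc2ccccc2)cc1)c1ccc(OCc2ccccc2)c(OCc2ccccc2)c1OCOC
F3 | step 3 | [3,4-bis(benzyloxy)-2-(methoxymethoxy)phenyl][(2S,3R)-3-[4-(benzyloxy)phenyl]oxiran-2-yl]methanone | O=C(c1ccc(OCc2ccccc2)c(OCc2ccccc2)c1OCOC)[C@H]1O[C@@H]1c1ccc(OCc2ccccc2)cc1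
F4 | step 5 | (2S,3R,4R)-7,8-bis(benzyloxy)-2-[4-(benzyloxy)phenyl]-3,4-epoxychromane (oxirane oxygen anti to the 2-aryl group) | O1[C@H]2[C@H](c3ccc(OCc4ccccc4)cc3)Oc3c(ccc(OCc4ccccc4)c3OCc3ccccc3)[C@@H]12
F5 | step 5 | 1-[4-hydroxy-2-(propan-2-yloxy)-1,3,2-benzodioxaborol-5-yl]ethan-1-one | CC(=O)c1ccc2OB(OC(C)C)Oc2c1O
F6 | step 5 | 1-{2,3,4-trihydroxy-5-[(2S,3R,4R)-7,8-bis(benzyloxy)-2-[4-(benzyloxy)phenyl]-3-hydroxychroman-4-yl]phenyl}ethan-1-one | CC(=O)c1cc([C@@H]2c3ccc(OCc4ccccc4)c(OCc4ccccc4)c3O[C@@H](c3ccc(OCc4ccccc4)cc3)[C@@H]2O)c(O)c(O)c1O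
F7 | step 7 | 1-{3,4-bis(benzyloxy)-5-[(2S,3R,4S)-7,8-bis(benzyloxy)-2-[4-(benzyloxy)phenyl]-3-(methoxymethoxy)chroman-4-yl]-2-(methoxymethoxy)phenyl}ethan-1-one | CC(=O)c1cc([C@@H]2c3ccc(OCc4ccccc4)c(OCc4ccccc4)c3O[C@@H](c3ccc(OCc4ccccc4)cc3)[C@@H]2OCOC)c(OCc2ccccc2)c(OCc2ccccc2)c1OCOC
F8 | step 7 | (E)-1-{3,4-bis(benzyloxy)-5-[(2S,3R,4S)-7,8-bis(benzyloxy)-2-[4-(benzyloxy)phenyl]-3-(methoxymethoxy)chroman-4-yl]-2-(methoxymethoxy)phenyl}-3-[4-(benzyloxy)phenyl]prop-2-en-1-one | O=C(/C=C/c1ccc(OCc2ccccc2)cc1)c1cc([C@@H]2c3ccc(OCc4ccccc4)c(OCc4ccccc4)c3O[C@@H](c3ccc(OCc4ccccc4)cc3)[C@@H]2OCOC)c(OCc2ccccc2)c(OCc2ccccc2)c1OCOC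
F9 | step 7 | {3,4-bis(benzyloxy)-5-[(2S,3R,4S)-7,8-bis(benzyloxy)-2-[4-(benzyloxy)phenyl]-3-(methoxymethoxy)chroman-4-yl]-2-(methoxymethoxy)phenyl}[(2R,3S)-3-[4-(benzyloxy)phenyl]oxiran-2-yl]methanone | O=C(c1cc([C@@H]2c3ccc(OCc4ccccc4)c(OCc4ccccc4)c3O[C@@H](c3ccc(OCc4ccccc4)cc3)[C@@H]2OCOC)c(OCc2ccccc2)c(OCc2ccccc2)c1OCOC)[C@@H]1O[C@H]1c1ccc(OCc2ccccc2)cc1
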